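## Retrosynthetic overview

- The last bond made joins the quaternary (S)-C(CH3)(vinyl) carbon to the E-alkenyl carbon. It is formed by copper-catalysed enantioselective SN2′ attack of an E-alkenylalane on (2E,6E)-farnesyl diethyl phosphate.
- The alkenylalane comes from a terminal alkyne, made from the ring methyl ketone (trans-dihydro-γ-irone). HWE adds exactly the two alkyne carbons, CuH conjugate reduction sets the (S)-CH(CH3), and ester → aldehyde → alkyne follows without homologation.
- The only ring, the cyclohexane, is closed once. Cp2TiCl opens a 2,2-disubstituted oxirane, and the tertiary radical bonds the future C(CH3)2 carbon to the ring CH that carries the side chain.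
- Feature used: the ring sequence C(CH3)2–CH(CH3)–CH2–CH2–C(=CH2)–CH(chain) is a C-methylated neryl unit. The exocyclic CH2 is the neryl methyl, and the chain lies 1,3-trans to the ring methyl, which is the result of a Z-alkene closing through a chair.
- The Z-epoxy alkene is reached from nerylacetone in five steps: ketal, SeO2, Sharpless epoxidation, cuprate opening, oxirane closure.

Key step: step 6

Assumption: the ligand antipodes named in steps 11 and 15 are those expected, by analogy with simple E-configured β-methyl enoates and prenyl-type phosphates, to give the (S) centres. If a model run shows the opposite sense, the mirror-image ligand is used and nothing else changes.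

## Route

Step 1
Reactants: 1 nerylacetone
Product: 2 nerylacetone ethylene ketal 2-[(3Z)-4,8-dimethylnona-3,7-dien-1-yl]-2-methyl-1,3-dioxolane
Conditions: HOCH2CH2OH (5 equiv), PPTS (5 mol %), toluene, Dean–Stark, reflux
Reagents that add atoms: ethylene glycol, OCCO
Why: Acid-catalysed ketalisation with azeotropic removal of water masks the ketone against the cuprate, hydrazine and base used later, and the weak acid leaves the isolated Z-alkene untouched.

Step 2
Reactants: 2 nerylacetone ethylene ketal
Product: 3 (2E,6Z)-2,6-dimethyl-9-(2-methyl-1,3-dioxolan-2-yl)nona-2,6-dien-1-ol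
Conditions: SeO2 (0.2 equiv), t-BuOOH (2.5 equiv), salicylic acid (0.1 equiv), CH2Cl2, 0 °C to rt; then NaBH4, MeOH, 0 °C
Reagents that add atoms: tert-butyl hydroperoxide, CC(C)(C)OO (oxygen passed on through SeO2, O=[Se]=O)
Why: SeO2 allylic oxidation (ene reaction followed by [2,3]-sigmatropic shift) takes the E-methyl group of the less hindered terminal isopropylidene alkene, and the borohydride treatment returns any over-oxidised enal to the E-allylic alcohol.

Step 3
Reactants: 3 E-allylic alcohol
Product: 4 (2R,3R)-epoxy alcohol [(2R,3R)-2-methyl-3-{(3Z)-3-methyl-6-(2-methyl-1,3-dioxolan-2-yl)hex-3-en-1-yl}oxiran-2-yl]methanol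
Conditions: Ti(OiPr)4 (10 mol %), D-(−)-diethyl tartrate (13 mol %), t-BuOOH (2 equiv, decane), 4 Å MS, CH2Cl2, −20 °C
Reagents that add atoms: tert-butyl hydroperoxide, CC(C)(C)OO
Why: The Sharpless asymmetric epoxidation touches only the allylic-alcohol alkene, and the D-(−)-tartrate catalyst delivers oxygen to the face that gives both new centres as (2R,3R), the mirror image of the (2S,3S) result known for L-(+)-tartrate on E-allylic alcohols.

Step 4
Reactants: 4 (2R,3R)-epoxy alcohol
Product: 5 (2S,3S,6Z)-2,3,6-trimethyl-9-(2-methyl-1,3-dioxolan-2-yl)non-6-ene-1,2-diol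
Conditions: Me2CuLi (4 equiv, from CuI and MeLi), Et2O, −30 to 0 °C; H2O work-up
Reagents that add atoms: lithium dimethylcuprate, [Li+].C[Cu-]C
Why: SN2 opening by the Gilman cuprate goes to the secondary C3 because C2 is fully substituted, and it proceeds with inversion, so the (3R) C–O carbon becomes the (3S) methyl-bearing stereocentre while the tertiary carbinol carbon is not touched.

Step 5
Reactants: 5 (2S,3S)-diol
Product: 7 Z-epoxy alkene 2-methyl-2-{(3Z,7S)-4-methyl-7-[(2S)-2-methyloxiran-2-yl]oct-3-en-1-yl}-1,3-dioxolane, via primary mesylate 6 (not isolated)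
Conditions: MsCl (1.05 equiv), Et3N (1.5 equiv), CH2Cl2, −10 °C; then K2CO3, MeOH, rt
Reagents that add atoms: methanesulfonyl chloride, CS(=O)(=O)Cl (its atoms stay in 6 only)
Why: Selective sulfonylation of the primary hydroxyl and base-induced 3-exo-tet Williamson closure by the tertiary alkoxide give the 2,2-disubstituted oxirane without breaking a bond at either stereocentre.

Step 6
Reactants: 7 Z-epoxy alkene
Product: 8 trans ring alcohol {(2S,6S)-1,2-dimethyl-5-methylidene-6-[2-(2-methyl-1,3-dioxolan-2-yl)ethyl]cyclohexyl}methanol (both epimers at C1)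
Conditions: Cp2TiCl2 (2.5 equiv), Mn dust (8 equiv), degassed THF, rt until green; 7 added slowly (final ca. 0.02 M), rt; H2O/NaHCO3 work-up in air
Reagents that add atoms: none
Why: Cp2TiCl (trivalent titanium, from Cp2TiCl2 and Mn) binds the oxirane oxygen and cleaves the C–O bond at the fully substituted carbon by single-electron transfer, giving the tertiary β-titanoxy radical and not the primary one. This is the Nugent–RajanBabu epoxide opening as used in titanocene-mediated cyclisations of epoxypolyprenes, and because the bulky reagent captures tertiary radicals slowly, the radical lives long enough to add to the alkene. The one ring closes 6-endo-trig, the radical attacking the CH terminus of the trisubstituted alkene because the 5-exo position is the fully substituted alkene carbon, and a tertiary ring radical results. The new ring CH stereocentre is set in a chair in which the existing (S)-methyl group is equatorial and the Z geometry forces the ketal-bearing chain axial, hence 1,3-trans (a chair with axial methyl would put methyl and chain syn-diaxial), while the carbon bearing CH3 and CH2O–Ti forms as both epimers, which is harmless because step 8 turns it into C(CH3)2. A second Cp2TiCl traps the ring radical, and the tertiary alkyl of tetravalent titanium loses a β-hydrogen from the freely rotating, least hindered methyl group, which gives the exocyclic methylene. The step needs regioselective oxirane opening, 6-endo closure, chair control and exocyclic termination, all secured by the substitution pattern named above, and a radical, unlike the tertiary cation, does not invite a 1,2-hydride shift from the neighbouring CH(CH3).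

Step 7
Reactants: 8 trans ring alcohol
Product: 9 (2S,6S)-1,2-dimethyl-5-methylidene-6-[2-(2-methyl-1,3-dioxolan-2-yl)ethyl]cyclohexane-1-carbaldehyde (both epimers at C1)
Conditions: n-Pr4N[RuO4] (5 mol %), NMO (1.5 equiv), 4 Å MS, CH2Cl2, rt
Reagents that add atoms: none
Why: The Ley–Griffith oxidation is neutral, so ketal and exocyclic alkene survive, and the aldehyde has no α-hydrogen and cannot enolise.

Step 8
Reactants: 9 neopentyl aldehyde
Product: 11 2-methyl-2-{2-[(1S,3S)-2,2,3-trimethyl-6-methylidenecyclohexyl]ethyl}-1,3-dioxolane, via hydrazone 10 (not isolated)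
Conditions: N2H4·H2O (10 equiv), KOH (6 equiv), diethylene glycol, N2, 120 °C, then 195 °C with removal of water
Reagents that add atoms: hydrazine, NN (nitrogen stays in 10 only)
Why: The Wolff–Kishner reduction (Huang-Minlon procedure) turns the non-enolisable aldehyde into the second geminal methyl group, so both epimers converge on one compound, and the base-stable ketal and the unactivated alkene are unaffected when air is excluded so that no diimide forms.

Step 9
Reactants: 11 gem-dimethyl ketal
Product: 12 trans-dihydro-γ-irone 4-[(1S,3S)-2,2,3-trimethyl-6-methylidenecyclohexyl]butan-2-one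
Conditions: PPTS (0.2 equiv), acetone/H2O (10:1), 50 °C
Reagents that add atoms: water, O
Why: Mild acid-catalysed ketal hydrolysis frees the methyl ketone under conditions too weak to protonate and shift the 1,1-disubstituted alkene.

Step 10
Reactants: 12 trans-dihydro-γ-irone; 13 triethyl phosphonoacetate
Product: 14 ethyl (2E)-3-methyl-5-[(1S,3S)-2,2,3-trimethyl-6-methylidenecyclohexyl]pent-2-enoate
Conditions: 13 (2 equiv), NaH (1.9 equiv), THF, 0 to 50 °C; chromatographic removal of the Z-isomer
Reagents that add atoms: triethyl phosphonoacetate 13, CCOC(=O)CP(=O)(OCC)OCC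
Why: The Horner–Wadsworth–Emmons olefination of the methyl ketone should favour the E-enoate with the larger chain trans to the ester, and the Z-isomer is removed because the two geometries would give opposite configurations in step 11.

Step 11
Reactants: 14 E-enoate
Product: 15 ethyl (3S)-3-methyl-5-[(1S,3S)-2,2,3-trimethyl-6-methylidenecyclohexyl]pentanoate
Conditions: Cu(OAc)2·H2O (3 mol %), (R)-DTBM-SEGPHOS (3 mol %), (EtO)2MeSiH (2 equiv), t-BuOH (2 equiv), toluene, 0 °C to rt
Reagents that add atoms: none
Why: Copper hydride catalysed asymmetric conjugate reduction (1,4-hydrosilylation) adds hydride under ligand control to the Re face of C3 of the E-enoate, which sets the (S)-methyl stereocentre, and it does not touch the isolated exocyclic alkene.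

Step 12
Reactants: 15 (S)-ester
Product: 16 (3S)-3-methyl-5-[(1S,3S)-2,2,3-trimethyl-6-methylidenecyclohexyl]pentanal
Conditions: i-Bu2AlH (1.1 equiv), toluene, −78 °C; H2O work-up
Reagents that add atoms: none
Why: Partial ester reduction at low temperature stops at the aluminium hemiacetal, which gives the aldehyde on work-up, and the β-stereocentre is not acidic.

Step 13
Reactants: 16 (S)-aldehyde
Product: 18 (3S)-3-methyl-5-[(1S,3S)-2,2,3-trimethyl-6-methylidenecyclohexyl]pent-1-yne, via alkenyl nonaflate 17 (not isolated)
Conditions: n-C4F9SO2F (1.3 equiv), phosphazene base P2-Et (2.6 equiv, added slowly), DMF, −20 °C to rt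
Reagents that add atoms: nonafluorobutane-1-sulfonyl fluoride, FS(=O)(=O)C(F)(F)C(F)(F)C(F)(F)C(F)(F)F (its atoms stay in 17 only)
Why: In this one-pot nonaflation–elimination the enolate is trapped on oxygen and a second equivalent of base eliminates nonaflate, so the two carbons added in step 10 become the two alkyne carbons (a diazophosphonate homologation would put one carbon too many between the methyl-bearing centre and the future alkene), and the now propargylic stereocentre is safe because the acetylenic C–H is far more acidic.

Step 14
Reactants: 19 (2E,6E)-farnesol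
Product: 20 diethyl (2E,6E)-farnesyl phosphate
Conditions: ClP(O)(OEt)2 (1.2 equiv), Et3N (1.5 equiv), DMAP (10 mol %), CH2Cl2, 0 °C
Reagents that add atoms: diethyl chlorophosphate, CCOP(=O)(Cl)OCC
Why: O-phosphorylation of the primary allylic alcohol under mild base installs the leaving group without allylic transposition or loss of alkene geometry.

Step 15
Reactants: 18 (S)-alkyne; 20 farnesyl diethyl phosphate
Product: 22 target (3S,6E)-3,7,11-trimethyl-3-{(1E,3S)-3-methyl-5-[(1S,3S)-2,2,3-trimethyl-6-methylidenecyclohexyl]pent-1-en-1-yl}dodeca-1,6,10-triene, via alkenylalane 21 (not isolated)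
Conditions: i-Bu2AlH (1.0 equiv), hexanes, 55 °C; then 20 (1.3 equiv), CuCl2·2H2O (5 mol %), silver carbene made with Ag2O from the (S,S)-4,5-diphenylimidazolinium salt bearing N-(2-sulfonatophenyl) and N-(2,6-diethylphenyl) groups (2.5 mol %), THF, −15 °C; H2O work-up
Reagents that add atoms: diisobutylaluminium hydride, CC(C)C[AlH]CC(C)C (aluminium and isobutyl groups stay in 21 only)
Why: syn-Hydroalumination of the terminal alkyne, which is faster than that of the hindered 1,1-disubstituted alkene, gives the E-alkenylalane, whose alkenyl group is transferred with retention in a copper-catalysed enantioselective allylic substitution (SN2′) at C3 of the E-trisubstituted phosphate, a known way to all-carbon quaternary vinyl centres from prenyl-type phosphates, and the bidentate sulfonate carbene ligand selects the alkene face and sets the (S)-quaternary carbon.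

## Compound list

1 | nerylacetone, (5Z)-6,10-dimethylundeca-5,9-dien-2-one | CC(=O)CC/C=C(/C)CCC=C(C)C | starting material
2 | nerylacetone ethylene ketal | CC1(OCCO1)CC/C=C(/C)CCC=C(C)C | intermediate
3 | (2E,6Z)-allylic alcohol | CC1(OCCO1)CC/C=C(/C)CC/C=C(\C)CO | intermediate
4 | (2R,3R)-epoxy alcohol | CC1(OCCO1)CC/C=C(/C)CC[C@H]2O[C@]2(C)CO | intermediate
5 | (2S,3S)-1,2-diol with new methyl group | CC1(OCCO1)CC/C=C(/C)CC[C@H](C)[C@](C)(O)CO | intermediate
6 | primary mesylate of 5 | CC1(OCCO1)CC/C=C(/C)CC[C@H](C)[C@](C)(O)COS(C)(=O)=O | intermediate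
7 | Z-epoxy alkene, 2,2-disubstituted oxirane | CC1(OCCO1)CC/C=C(/C)CC[C@H](C)[C@@]2(C)CO2 | intermediate
8 | trans ring alcohol with exocyclic methylene, epimers at the C(CH3)(CH2OH) carbon | CC1(OCCO1)CC[C@H]2C(=C)CC[C@H](C)C2(C)CO | intermediate
9 | neopentyl aldehyde, epimers at the C(CH3)(CHO) carbon | CC1(OCCO1)CC[C@H]2C(=C)CC[C@H](C)C2(C)C=O | intermediate
10 | hydrazone of 9 | CC1(OCCO1)CC[C@H]2C(=C)CC[C@H](C)C2(C)C=NN | intermediate
11 | gem-dimethyl ring ketal | CC1(OCCO1)CC[C@H]2C(=C)CC[C@H](C)C2(C)C | intermediate
12 | trans-dihydro-γ-irone | CC(=O)CC[C@H]1C(=C)CC[C@H](C)C1(C)C | intermediate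
13 | triethyl phosphonoacetate | CCOC(=O)CP(=O)(OCC)OCC | starting material
14 | E-enoate | CCOC(=O)/C=C(\C)CC[C@H]1C(=C)CC[C@H](C)C1(C)C | intermediate
15 | (3S)-ester | CCOC(=O)C[C@@H](C)CC[C@H]1C(=C)CC[C@H](C)C1(C)C | intermediate
16 | (3S)-aldehyde | O=CC[C@@H](C)CC[C@H]1C(=C)CC[C@H](C)C1(C)C | intermediate
17 | alkenyl nonaflate, E/Z mixture | FC(F)(F)C(F)(F)C(F)(F)C(F)(F)S(=O)(=O)OC=C[C@@H](C)CC[C@H]1C(=C)CC[C@H](C)C1(C)C | intermediate
18 | (3S)-terminal alkyne | C#C[C@@H](C)CC[C@H]1C(=C)CC[C@H](C)C1(C)C | intermediate
19 | (2E,6E)-farnesol | CC(C)=CCC/C(C)=C/CC/C(C)=C/CO | starting material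
20 | diethyl (2E,6E)-farnesyl phosphate | CC(C)=CCC/C(C)=C/CC/C(C)=C/COP(=O)(OCC)OCC | intermediate
21 | (E)-alkenyl(diisobutyl)alane | CC(C)C[Al](CC(C)C)/C=C/[C@@H](C)CC[C@H]1C(=C)CC[C@H](C)C1(C)C | intermediate
22 | CNP0322301.1 | C=C[C@@](C)(/C=C/[C@@H](C)CC[C@H]1C(=C)CC[C@H](C)C1(C)C)CC/C=C(\C)CCC=C(C)C | target

## Step count and risks

Total step count: 15. Longest linear sequence: 14 (steps 1–13 and 15).

**Step 6.**
- What may go wrong: the tertiary alkyltitanium may lose a ring hydrogen instead of a methyl hydrogen, or the ring radical may disproportionate. In either case alkene regiocontrol is lost although the ring has closed.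
- Fallback: it sets out from 7 and comes back at 8. It replaces control in the termination by a stepwise alkene transposition.
- The closure is accepted whatever the alkene position, and the endocyclic trisubstituted alkene isomer F1 is separated on AgNO3-impregnated silica.
- m-CPBA/NaHCO3 converts its only alkene into the ring epoxide F2.
- Diethylaluminium 2,2,6,6-tetramethylpiperidide (from Et2AlCl and the lithium amide) removes a proton from the methyl group on the tertiary epoxide carbon and gives the exocyclic allylic alcohol F3.
- ClCO2Me/pyridine gives the bis(methyl carbonate) F4.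
- Formate hydrogenolysis under zerovalent palladium (Pd(OAc)2, P(n-Bu)3, HCO2H/Et3N, THF) ionises only the allylic carbonate. It delivers hydride to the more substituted allyl terminus and leaves the exocyclic methylene in the mono-carbonate F5.
- K2CO3/MeOH then returns 8.

**Step 15.**
- What may go wrong: the face selection by the copper catalyst may be poor with this branched, precious alkenylalane, or isobutyl transfer and SN2 attack may compete. The epimers at the remote quaternary carbon would be hard to separate.
- Fallback: it sets out from 18 and 19 and comes back at 22. It replaces catalyst control by stereospecific epoxide opening.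
- Sharpless epoxidation of 19 (Ti(OiPr)4, D-(−)-diethyl tartrate, t-BuOOH) gives (2R,3R)-2,3-epoxyfarnesol F6.
- Alkyne 18 is converted (n-BuLi, then Me2AlCl) into the dimethylalkynylalane F7.
- F7 opens the pre-metalated epoxy alcohol at the tertiary C3 with inversion and gives the alkynyl diol F8, which already holds the quaternary centre in the required sense.
- A Corey–Winter sequence (thiocarbonyldiimidazole, then P(OMe)3, heat) passes through the cyclic thionocarbonate F9 and turns the diol into the vinyl group of the 1,4-enyne F10.
- Na/NH3(l), t-BuOH reduces the internal alkyne to the E-alkene of 22 and leaves the isolated alkenes alone.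

**Step 13.**
- What may go wrong: aldol self-condensation of the aldehyde under the strong base may compete, or base-induced alkyne–allene isomerisation may erode the propargylic stereocentre.
- Fallback: it sets out from 15 and comes back at 18. It first removes one carbon and then homologates.
- Enolate hydroxylation (KN(SiMe3)2, 2-(phenylsulfonyl)-3-phenyloxaziridine, −78 °C) gives the α-hydroxy ester F11.
- LiAlH4 gives the 1,2-diol F12.
- NaIO4 cleaves it to the α-methyl aldehyde F13.
- The Ohira–Bestmann reaction (dimethyl (1-diazo-2-oxopropyl)phosphonate, K2CO3, MeOH, 0 °C) adds the single missing carbon and gives 18.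

## Further compounds

F1 | step 6 | endocyclic (trisubstituted) alkene isomer of 8 | CC1(OCCO1)CC[C@H]2C(C)=CC[C@H](C)C2(C)CO
F2 | step 6 | ring epoxide of F1 | CC1(OCCO1)CC[C@H]2C3(C)OC3C[C@H](C)C2(C)CO
F3 | step 6 | exocyclic allylic alcohol (diol) | CC1(OCCO1)CC[C@H]2C(=C)C(O)C[C@H](C)C2(C)CO
F4 | step 6 | bis(methyl carbonate) of F3 | CC1(OCCO1)CC[C@H]2C(=C)C(OC(=O)OC)C[C@H](C)C2(C)COC(=O)OC
F5 | step 6 | methyl carbonate of 8 | CC1(OCCO1)CC[C@H]2C(=C)CC[C@H](C)C2(C)COC(=O)OC
F6 | step 15 | (2R,3R)-2,3-epoxyfarnesol | OC[C@H]1O[C@]1(C)CC/C=C(\C)CCC=C(C)C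
F7 | step 15 | dimethylalkynylalane of 18 | C[Al](C)C#C[C@@H](C)CC[C@H]1C(=C)CC[C@H](C)C1(C)C
F8 | step 15 | alkynyl 1,2-diol with quaternary centre | OC[C@@H](O)[C@@](C)(C#C[C@@H](C)CC[C@H]1C(=C)CC[C@H](C)C1(C)C)CC/C=C(\C)CCC=C(C)C
F9 | step 15 | cyclic thionocarbonate of F8 | S=C1OC[C@@H](O1)[C@@](C)(C#C[C@@H](C)CC[C@H]2C(=C)CC[C@H](C)C2(C)C)CC/C=C(\C)CCC=C(C)C
F10 | step 15 | 1,4-enyne, alkyne analogue of 22 | C=C[C@@](C)(C#C[C@@H](C)CC[C@H]1C(=C)CC[C@H](C)C1(C)C)CC/C=C(\C)CCC=C(C)C
F11 | step 13 | α-hydroxy ester, epimers at the carbinol carbon | CCOC(=O)C(O)[C@@H](C)CC[C@H]1C(=C)CC[C@H](C)C1(C)C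
F12 | step 13 | 1,2-diol, epimers at the carbinol carbon | OCC(O)[C@@H](C)CC[C@H]1C(=C)CC[C@H](C)C1(C)C
F13 | step 13 | (2S)-2-methyl-4-[(1S,3S)-2,2,3-trimethyl-6-methylidenecyclohexyl]butanal | O=C[C@@H](C)CC[C@H]1C(=C)CC[C@H](C)C1(C)C
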